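**Strategy**

Ring A is opened across C2–C3 and C1–C6. The C3–H that sits beside the three contiguous bromines on C4, C5 and C6 of ring A is read as the carbon chain of a 2,3,4-tribromothiophene 1,1-dioxide, and the neighbouring oxygens on C1 and C2 as an aryloxy ketene bis(silyl) acetal that already carries ring B. One operation, an inverse-electron-demand [4+2] addition followed by loss of SO2 and of Me3SiOH, should deliver fully substituted ring A as its silyl ether, so no late bromination is needed. Its precursor pair is the tribromo sulfone diene and the bis(trimethylsilyl) ketene acetal of (2,4-dibromophenoxy)acetic acid.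

Key step: step 5

Remark: compounds 10 and 11 and their fallback analogues are racemic and of undefined endo/exo configuration; all their stereocentres vanish on aromatisation, so none is specified. The target has no stereocentre.

**Route**

Step 1
Reactants: 1 tetrabromothiophene
Product: 3 2,3,4-tribromothiophene, via 3,4,5-tribromo-2-thienyllithium 2 (not isolated)
Conditions: n-BuLi (1.0 equiv), THF, −78 °C; then H2O, −78 °C → rt
Reagents that add atoms: none
Why: Bromine–lithium exchange on a polybromothiophene is fastest at an α-position, so one equivalent of n-BuLi should give the α-lithio species cleanly, and protonation replaces that single bromine by hydrogen.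

Step 2
Reactants: 3 2,3,4-tribromothiophene
Product: 4 2,3,4-tribromothiophene 1,1-dioxide
Conditions: CF3CO3H [from (CF3CO)2O and 30% aq H2O2], CH2Cl2, 0 °C → rt; product kept cold and used soon
Reagents that add atoms: peroxytrifluoroacetic acid, OOC(=O)C(F)(F)F (made in the flask from trifluoroacetic anhydride and hydrogen peroxide, OO)
Why: Electrophilic S-oxidation by the strongest common peracid is the established way to turn electron-poor polyhalothiophenes into their 1,1-dioxides, the sulfoxide stage being oxidised faster than the thiophene.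

Step 3
Reactants: 5 2,4-dibromophenol; 6 bromoacetic acid
Product: 7 (2,4-dibromophenoxy)acetic acid
Conditions: NaOH (2.2 equiv), H2O, reflux; then HCl (aq) to pH 1
Reagents that add atoms: none
Why: Williamson ether synthesis, SN2 attack of the phenoxide on bromoacetate, is the classical preparation of aryloxyacetic acids.

Step 4
Reactants: 7 (2,4-dibromophenoxy)acetic acid
Product: 9 2-(2,4-dibromophenoxy)-1,1-bis(trimethylsilyloxy)ethene, via trimethylsilyl (2,4-dibromophenoxy)acetate 8 (not isolated)
Conditions: LiN(SiMe3)2 (1.0 equiv), Me3SiCl (2.3 equiv), THF, −78 → 0 °C; then LiN(SiMe3)2 (1.1 equiv), −78 °C → rt; evaporate, pentane, filter under Ar, high vacuum (amine-free)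
Reagents that add atoms: chlorotrimethylsilane, C[Si](C)(C)Cl
Why: O-silylation of the lithium carboxylate followed by ester enolisation with in situ O-silylation (the internal-quench enol silylation used for glycolate esters) should give the ketene bis(silyl) acetal, and LiN(SiMe3)2 is chosen over LDA because it is too weak to metalate the ring CH between the two bromines of ring B.

Step 5
Reactants: 4 2,3,4-tribromothiophene 1,1-dioxide; 9 2-(2,4-dibromophenoxy)-1,1-bis(trimethylsilyloxy)ethene
Product: 12 [2,3,4-tribromo-6-(2,4-dibromophenoxy)phenoxy]trimethylsilane, via bridged sulfone cycloadduct 10 (not isolated), via bis(silyloxy)cyclohexadiene 11 (not isolated)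
Conditions: 9 (2.0 equiv), toluene, −20 °C → rt, then 80 °C, Ar
Reagents that add atoms: none
Why: Proposed new method: the electron-poor sulfone diene 4 and the electron-rich alkene 9 should combine in an asynchronous inverse-electron-demand Diels–Alder reaction in which the nucleophilic aryloxy-bearing carbon of 9 bonds first to the unsubstituted α-carbon of 4 (ring A C2–C3) and the silyloxy-stabilised acetal carbon then closes on the brominated α-carbon (ring A C1–C6), so ring A is closed as the six-membered ring of a [4+2] cycloaddition. Bridged sulfone 10 should then extrude SO2 cheletropically to give diene 11, whose C1 ketal ionises with help of the second silyloxy group and loses the C2 hydrogen as Me3SiOH under the driving force of aromatisation. The closest known reaction type is the Diels–Alder reaction of tetrahalo- and 3,4-dihalothiophene 1,1-dioxides with enol ethers and other electron-rich alkenes, followed by SO2 loss and aromatising elimination; a ketene bis(silyl) acetal has not been shown as the partner. No stereocentre survives in 12, so the endo or exo course of the addition and the configuration at the aryloxy carbon do not matter. The one selectivity needed is the orientation of the two partners, which should follow from attack at the less hindered CH terminus and from the better stabilisation of the developing negative charge on the brominated α-sulfonyl carbon. Two equivalents of 9 are used because the Me3SiOH set free protonates the ketene acetal.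

Step 6
Reactants: 12 [2,3,4-tribromo-6-(2,4-dibromophenoxy)phenoxy]trimethylsilane
Product: 13 2,3,4-tribromo-6-(2,4-dibromophenoxy)phenol
Conditions: HCl (1 M aq), THF, rt
Reagents that add atoms: none
Why: Acid hydrolysis of an aryl trimethylsilyl ether is fast and leaves the diaryl ether and the aryl bromides untouched.

**Compound list**

1 | tetrabromothiophene | Brc1sc(Br)c(Br)c1Br | starting material
2 | 3,4,5-tribromo-2-thienyllithium | [Li]c1sc(Br)c(Br)c1Br | intermediate
3 | 2,3,4-tribromothiophene | Brc1scc(Br)c1Br | intermediate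
4 | 2,3,4-tribromothiophene 1,1-dioxide | O=S1(=O)C=C(Br)C(Br)=C1Br | intermediate
5 | 2,4-dibromophenol | Oc1ccc(Br)cc1Br | starting material
6 | bromoacetic acid | OC(=O)CBr | starting material
7 | (2,4-dibromophenoxy)acetic acid | OC(=O)COc1ccc(Br)cc1Br | intermediate
8 | trimethylsilyl (2,4-dibromophenoxy)acetate | C[Si](C)(C)OC(=O)COc1ccc(Br)cc1Br | intermediate
9 | 2-(2,4-dibromophenoxy)-1,1-bis(trimethylsilyloxy)ethene | C[Si](C)(C)OC(O[Si](C)(C)C)=COc1ccc(Br)cc1Br | intermediate
10 | 1,2,3-tribromo-5-(2,4-dibromophenoxy)-6,6-bis(trimethylsilyloxy)-7-thiabicyclo[2.2.1]hept-2-ene 7,7-dioxide (racemic, endo/exo undefined) | O=S1(=O)C2C(Oc3ccc(Br)cc3Br)C(O[Si](C)(C)C)(O[Si](C)(C)C)C1(Br)C(Br)=C2Br | intermediate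
11 | 1,2,3-tribromo-5-(2,4-dibromophenoxy)-6,6-bis(trimethylsilyloxy)cyclohexa-1,3-diene (racemic) | C[Si](C)(C)OC1(O[Si](C)(C)C)C(Oc2ccc(Br)cc2Br)C=C(Br)C(Br)=C1Br | intermediate
12 | [2,3,4-tribromo-6-(2,4-dibromophenoxy)phenoxy]trimethylsilane | C[Si](C)(C)Oc1c(Oc2ccc(Br)cc2Br)cc(Br)c(Br)c1Br | intermediate
13 | 2,3,4-tribromo-6-(2,4-dibromophenoxy)phenol | Oc1c(Oc2ccc(Br)cc2Br)cc(Br)c(Br)c1Br | target

**Step count**

Total steps: 6 (convergent). Longest linear sequence: 4 steps (steps 1, 2, 5, 6 or steps 3, 4, 5, 6).

**Steps most likely to fail**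

Step 5 (carries the label "Proposed new method:"). The two partners may add in the reverse orientation, which would give the 3,4,5-tribromo arrangement on ring A. The reaction may also stop at conjugate addition with silyl transfer and no ring closure, or the ketene acetal may be consumed by the silanol set free. The fallback uses known chemistry only, sets out from 5 and comes back at 13. SNAr of 5 on commercial 5-bromo-2-fluorobenzaldehyde (K2CO3, N,N-dimethylacetamide, 120 °C) should give 5-bromo-2-(2,4-dibromophenoxy)benzaldehyde F1. Baeyer–Villiger oxidation (mCPBA, CH2Cl2) should give 5-bromo-2-(2,4-dibromophenoxy)phenyl formate F2, which KOH in MeOH cleaves to 5-bromo-2-(2,4-dibromophenoxy)phenol F3. Br2 (2 equiv, AcOH, rt) should then brominate ring A para and ortho to the free hydroxyl, at C4 and C6 beside the bromine already on C5, to reach 13; ring B is deactivated by its two bromines.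

Step 2. Oxidation at the sulfur of the strongly deactivated thiophene may stay incomplete, and the sulfoxide stage or the dioxide may dimerise through the double bond that carries hydrogen. The fallback changes the diene and moves one bromination to the end; it sets out from 9 and comes back at 13. Commercial 3,4-dibromothiophene, less deactivated, is oxidised (CF3CO3H, CH2Cl2) to 3,4-dibromothiophene 1,1-dioxide F4, a symmetrical diene for which orientation is not an issue. With 9 under the conditions of step 5 it should pass through 2,3-dibromo-5-(2,4-dibromophenoxy)-6,6-bis(trimethylsilyloxy)-7-thiabicyclo[2.2.1]hept-2-ene 7,7-dioxide F5 and 2,3-dibromo-5-(2,4-dibromophenoxy)-6,6-bis(trimethylsilyloxy)cyclohexa-1,3-diene F6 to [4,5-dibromo-2-(2,4-dibromophenoxy)phenoxy]trimethylsilane F7. Dilute HCl should give 4,5-dibromo-2-(2,4-dibromophenoxy)phenol F8. Br2 (1 equiv, AcOH, 0 °C) should then enter the only free position ortho to the hydroxyl, C6 of ring A, to give 13.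

Step 4. The amide may attack silicon of the silyl ester instead of removing the α-proton, the ester may self-condense, or the labile trimethylsilyl acetal may hydrolyse while the lithium salts are removed. The fallback uses soft enolisation without any lithium base and a more robust silyl group; it sets out from 7 and comes back at 13. tBuMe2SiOTf (2.2 equiv) and Et3N in CH2Cl2 should give, via tert-butyldimethylsilyl (2,4-dibromophenoxy)acetate F9, 1,1-bis(tert-butyldimethylsilyloxy)-2-(2,4-dibromophenoxy)ethene F10, which is stable enough to be freed from the ammonium triflate by pentane extraction. With 4 under the conditions of step 5 it should pass through 1,2,3-tribromo-5-(2,4-dibromophenoxy)-6,6-bis(tert-butyldimethylsilyloxy)-7-thiabicyclo[2.2.1]hept-2-ene 7,7-dioxide F11 and 1,2,3-tribromo-5-(2,4-dibromophenoxy)-6,6-bis(tert-butyldimethylsilyloxy)cyclohexa-1,3-diene F12 to tert-butyl[2,3,4-tribromo-6-(2,4-dibromophenoxy)phenoxy]dimethylsilane F13. Bu4NF in THF should cleave this to 13.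

**Further compounds**

F1 | step 5 | 5-bromo-2-(2,4-dibromophenoxy)benzaldehyde | O=Cc1cc(Br)ccc1Oc1ccc(Br)cc1Br
F2 | step 5 | 5-bromo-2-(2,4-dibromophenoxy)phenyl formate | O=COc1cc(Br)ccc1Oc1ccc(Br)cc1Br
F3 | step 5 | 5-bromo-2-(2,4-dibromophenoxy)phenol | Oc1cc(Br)ccc1Oc1ccc(Br)cc1Br
F4 | step 2 | 3,4-dibromothiophene 1,1-dioxide | O=S1(=O)C=C(Br)C(Br)=C1
F5 | step 2 | 2,3-dibromo-5-(2,4-dibromophenoxy)-6,6-bis(trimethylsilyloxy)-7-thiabicyclo[2.2.1]hept-2-ene 7,7-dioxide (racemic, endo/exo undefined) | O=S1(=O)C2C(Oc3ccc(Br)cc3Br)C(O[Si](C)(C)C)(O[Si](C)(C)C)C1C(Br)=C2Br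
F6 | step 2 | 2,3-dibromo-5-(2,4-dibromophenoxy)-6,6-bis(trimethylsilyloxy)cyclohexa-1,3-diene (racemic) | C[Si](C)(C)OC1(O[Si](C)(C)C)C(Oc2ccc(Br)cc2Br)C=C(Br)C(Br)=C1
F7 | step 2 | [4,5-dibromo-2-(2,4-dibromophenoxy)phenoxy]trimethylsilane | C[Si](C)(C)Oc1cc(Br)c(Br)cc1Oc1ccc(Br)cc1Br
F8 | step 2 | 4,5-dibromo-2-(2,4-dibromophenoxy)phenol | Oc1cc(Br)c(Br)cc1Oc1ccc(Br)cc1Br
F9 | step 4 | tert-butyldimethylsilyl (2,4-dibromophenoxy)acetate | CC(C)(C)[Si](C)(C)OC(=O)COc1ccc(Br)cc1Br
F10 | step 4 | 1,1-bis(tert-butyldimethylsilyloxy)-2-(2,4-dibromophenoxy)ethene | CC(C)(C)[Si](C)(C)OC(O[Si](C)(C)C(C)(C)C)=COc1ccc(Br)cc1Br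
F11 | step 4 | 1,2,3-tribromo-5-(2,4-dibromophenoxy)-6,6-bis(tert-butyldimethylsilyloxy)-7-thiabicyclo[2.2.1]hept-2-ene 7,7-dioxide (racemic, endo/exo undefined) | O=S1(=O)C2C(Oc3ccc(Br)cc3Br)C(O[Si](C)(C)C(C)(C)C)(O[Si](C)(C)C(C)(C)C)C1(Br)C(Br)=C2Br
F12 | step 4 | 1,2,3-tribromo-5-(2,4-dibromophenoxy)-6,6-bis(tert-butyldimethylsilyloxy)cyclohexa-1,3-diene (racemic) | CC(C)(C)[Si](C)(C)OC1(O[Si](C)(C)C(C)(C)C)C(Oc2ccc(Br)cc2Br)C=C(Br)C(Br)=C1Br
F13 | step 4 | tert-butyl[2,3,4-tribromo-6-(2,4-dibromophenoxy)phenoxy]dimethylsilane | CC(C)(C)[Si](C)(C)Oc1c(Oc2ccc(Br)cc2Br)cc(Br)c(Br)c1Br
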